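**Retrosynthetic overview**
- The last disconnection is the ester C–O bond: ent-labda-8(17),13(16),14-trien-19-ol plus methyl p-coumarate (acyl transfer, no protecting group).
- The 2-substituted butadiene comes from a (Z)-2-ene-1,4-diol by reductive 1,4-elimination, and the ene-diol from a butenolide by hydride reduction.
- The C3 methylene comes from a 3,19-O-benzylidene acetal by radical redox rearrangement (C3–O cleaved, C19 benzoate formed); the butenolide comes from the 14-acetate by SN2′ hydride delivery.
- The trans-decalin, the exocyclic methylene and the stereocentres C4, C5, C9 and C10 are taken intact from andrographolide. No ring is formed (the lactone is opened) and no C–C bond is made.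

Convention: ent-labdane numbering is used; C19 is the oxygenated carbon on C4, cis to the C10 methyl. The target's C4/C5/C9/C10 configuration is identical to that of andrographolide.

**Step 1**
Reactants: 1 andrographolide
Product: 2 3,19-O-[(R)-benzylidene]andrographolide
Conditions: PhCH(OMe)2, PPTS (cat.), DMF, 50 °C, reduced pressure
Reagents that add atoms: benzaldehyde dimethyl acetal, COC(OC)c1ccccc1
Why: Acid-catalysed transacetalisation closes a 1,3-dioxane on the C3-OH/C19-OH pair (the lone 14-OH cannot form a ring) and equilibrates to the equatorial-phenyl diastereomer, which sets the (R) acetal carbon.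

**Step 2**
Reactants: 2 3,19-O-[(R)-benzylidene]andrographolide
Product: 3 14-O-acetyl-3,19-O-[(R)-benzylidene]andrographolide
Conditions: Ac2O, pyridine, DMAP (cat.), CH2Cl2, 0 °C to rt
Reagents that add atoms: acetic anhydride, CC(=O)OC(C)=O
Why: DMAP-catalysed O-acylation of the only free hydroxyl (allylic C14-OH) turns it into a leaving group; no stereocentre is touched.

**Step 3**
Reactants: 3 14-O-acetyl-3,19-O-[(R)-benzylidene]andrographolide
Product: 4 3,19-O-[(R)-benzylidene]-14-deoxyandrographolide
Conditions: NaBH4, THF/MeOH, −20 to 0 °C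
Reagents that add atoms: none
Why: SN2′ reduction: conjugate hydride addition at C12 of the α-alkylidene lactone gives the enolate, which expels the C14 acetate (E1cB) to form the endocyclic butenolide, as Morita–Baylis–Hillman acetates and andrographolide 14-acetates do with soft nucleophiles; the C14 stereocentre is removed.

**Step 4**
Reactants: 4 3,19-O-[(R)-benzylidene]-14-deoxyandrographolide
Product: 5 19-O-benzoyl-3,14-dideoxyandrographolide (andrograpanin 19-benzoate)
Conditions: iPr3SiSH (10 mol%), 2,2-bis(tert-butylperoxy)butane (10 mol%), 2,4,6-collidine (10 mol%), PhCl, 130 °C, degassed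
Reagents that add atoms: none
Why: Thiol-catalysed radical-chain redox rearrangement of a benzylidene acetal (Roberts): the thiyl radical abstracts the acetal H, the 2-phenyl-1,3-dioxan-2-yl radical undergoes β-scission at the C3–O bond of the cis-fused ring to give the benzoate and the secondary C3 radical (not the neopentylic primary C19 radical), and the thiol returns H to C3; the C3 and acetal stereocentres disappear.

**Step 5**
Reactants: 5 19-O-benzoyl-3,14-dideoxyandrographolide
Product: 6 ent-labda-8(17),13Z-diene-15,16,19-triol
Conditions: DIBAL-H (6 equiv), CH2Cl2, −78 to 0 °C; Rochelle salt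
Reagents that add atoms: none
Why: DIBAL-H 1,2-reduction of the butenolide (through the lactol) gives the (Z)-2-ene-1,4-diol with the ring-derived cis geometry kept, and the same reagent cleaves the benzoate to the free C19 alcohol.

**Step 6**
Reactants: 6 ent-labda-8(17),13Z-diene-15,16,19-triol
Product: 7 ent-labda-8(17),13(16),14-trien-19-ol
Conditions: TiCl3/LiAlH4 (2:1), THF, 0 °C to reflux
Reagents that add atoms: none
Why: Low-valent titanium reductive 1,4-elimination of a 2-ene-1,4-diol (Walborsky/McMurry-type deoxygenation) gives the 2-substituted buta-1,3-diene; the saturated neopentylic 19-OH is not deoxygenated.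

**Step 7**
Reactants: 7 ent-labda-8(17),13(16),14-trien-19-ol; 8 methyl (E)-4-hydroxycinnamate (3 equiv)
Product: 9 ent-labda-8(17),13(16),14-trien-19-yl (E)-4-hydroxycinnamate
Conditions: Zn4(OCOCF3)6O (5 mol%), DMAP (20 mol%), BHT (cat.), PhMe, 100 °C, 5 Å MS
Reagents that add atoms: none
Why: Proposed new method: μ4-oxo-tetranuclear zinc cluster (DMAP co-ligand) catalysed transesterification of an unprotected phenolic cinnamate onto a neopentylic axial primary carbinol. Two neighbouring Zn centres hold the C19 alkoxide and the ester carbonyl, so acyl transfer runs through a compact dinuclear tetrahedral intermediate; the phenol is not acylated because aryl ester formation from a methyl ester is uphill and reversible (no oligomers, no protecting group); the near-neutral catalyst should leave the exocyclic alkene, the 1,3-diene and the (E)-enoate untouched (no oxa-Michael addition); MeOH trapping on 5 Å sieves with excess 8 drives the equilibrium. The closest known reaction type is the Zn4(OCOCF3)6O-catalysed transesterification of methyl esters with unhindered primary and secondary alcohols, which has not been shown for a hindered C4-neopentylic diterpenol or with a free-phenol acyl donor; no stereocentre is formed and the E geometry is carried over from 8.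

**Compound list**
1 | andrographolide | O=C1OC[C@@H](O)/C1=C\C[C@@H]2C(=C)CC[C@@H]3[C@](C)(CO)[C@H](O)CC[C@@]23C | starting material
2 | 3,19-O-[(R)-benzylidene]andrographolide | O=C1OC[C@@H](O)/C1=C\C[C@@H]2C(=C)CC[C@@H]3[C@]4(C)CO[C@@H](c5ccccc5)O[C@@H]4CC[C@@]23C | intermediate
3 | 14-O-acetyl-3,19-O-[(R)-benzylidene]andrographolide | O=C1OC[C@@H](OC(C)=O)/C1=C\C[C@@H]2C(=C)CC[C@@H]3[C@]4(C)CO[C@@H](c5ccccc5)O[C@@H]4CC[C@@]23C | intermediate
4 | 3,19-O-[(R)-benzylidene]-14-deoxyandrographolide | O=C1OCC=C1CC[C@@H]2C(=C)CC[C@@H]3[C@]4(C)CO[C@@H](c5ccccc5)O[C@@H]4CC[C@@]23C | intermediate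
5 | 19-O-benzoyl-3,14-dideoxyandrographolide (andrograpanin 19-benzoate) | O=C1OCC=C1CC[C@@H]2C(=C)CC[C@@H]3[C@](C)(COC(=O)c4ccccc4)CCC[C@@]23C | intermediate
6 | ent-labda-8(17),13Z-diene-15,16,19-triol | OC/C=C(\CO)CC[C@@H]1C(=C)CC[C@@H]2[C@](C)(CO)CCC[C@@]12C | intermediate
7 | ent-labda-8(17),13(16),14-trien-19-ol | C=CC(=C)CC[C@@H]1C(=C)CC[C@@H]2[C@](C)(CO)CCC[C@@]12C | intermediate
8 | methyl (E)-4-hydroxycinnamate | COC(=O)/C=C/c1ccc(O)cc1 | starting material
9 | ent-labda-8(17),13(16),14-trien-19-yl (E)-4-hydroxycinnamate (CNP0131099.1) | C=CC(=C)CC[C@@H]1C(=C)CC[C@@H]2[C@](C)(COC(=O)/C=C/c3ccc(O)cc3)CCC[C@@]12C | target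

**Totals**
Total step count: 7. Longest linear sequence: 7 (1 to 9).

**Three steps most likely to fail**

Step 4. Thiyl radicals may add to or isomerise the exocyclic alkene and stall the chain, or the β-scission may be unselective. The fallback sets out from 4 and uses Barton deoxygenation. The acetal is hydrolysed (80% aq. AcOH, 50 °C) to 14-deoxyandrographolide F1. The 3,19-diol is closed with 1,1′-thiocarbonyldiimidazole (DMAP, THF, reflux) to 14-deoxyandrographolide 3,19-cyclic thionocarbonate F2. Bu3SnH/AIBN (PhMe, 110 °C) fragments it at the secondary C3–O bond to the 19-O-[(tributylstannylthio)carbonyl] derivative F3 (not isolated). Mild hydrolysis (K2CO3, aq. MeOH) gives andrograpanin F4, which comes back to the route at 6 under the DIBAL-H conditions of step 5.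

Step 6. The low-valent titanium elimination may be incomplete or give over-reduced material in the presence of the free 19-OH. The fallback sets out from 6. PBr3 (Et2O, −20 °C) converts the two allylic hydroxyls into (Z)-15,16-dibromo-ent-labda-8(17),13-dien-19-ol F5; the neopentylic 19-OH is only transiently phosphitylated and returns on aqueous work-up. Reductive 1,4-debromination with zinc dust (THF, rt) comes back to the route at 7.

Step 7 (the proposed new step). Acyl transfer to the hindered carbinol may be too slow, the phenol may inhibit the zinc catalyst, or the diene may suffer on prolonged heating. The fallback sets out from 7 and uses a protected acyl donor. Steglich acylation with commercial (E)-4-acetoxycinnamic acid (EDC·HCl, DMAP, CH2Cl2, rt) gives ent-labda-8(17),13(16),14-trien-19-yl (E)-4-acetoxycinnamate F6. Selective methanolysis of the aryl acetate (K2CO3 cat., MeOH, 0 °C) comes back to the route at 9.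

**Further compounds**
F1 | step 4 | 14-deoxyandrographolide | O=C1OCC=C1CC[C@@H]2C(=C)CC[C@@H]3[C@](C)(CO)[C@H](O)CC[C@@]23C
F2 | step 4 | 14-deoxyandrographolide 3,19-cyclic thionocarbonate | O=C1OCC=C1CC[C@@H]2C(=C)CC[C@@H]3[C@]4(C)COC(=S)O[C@@H]4CC[C@@]23C
F3 | step 4 | 19-O-[(tributylstannylthio)carbonyl]-3,14-dideoxyandrographolide | O=C1OCC=C1CC[C@@H]2C(=C)CC[C@@H]3[C@](C)(COC(=O)S[Sn](CCCC)(CCCC)CCCC)CCC[C@@]23C
F4 | step 4 | andrograpanin (3,14-dideoxyandrographolide) | O=C1OCC=C1CC[C@@H]2C(=C)CC[C@@H]3[C@](C)(CO)CCC[C@@]23C
F5 | step 6 | (Z)-15,16-dibromo-ent-labda-8(17),13-dien-19-ol | BrC/C=C(\CBr)CC[C@@H]1C(=C)CC[C@@H]2[C@](C)(CO)CCC[C@@]12C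
F6 | step 7 | ent-labda-8(17),13(16),14-trien-19-yl (E)-4-acetoxycinnamate | C=CC(=C)CC[C@@H]1C(=C)CC[C@@H]2[C@](C)(COC(=O)/C=C/c3ccc(OC(C)=O)cc3)CCC[C@@]12C
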